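**Retrosynthetic overview** (isochromene numbering of the target: C1, O2, C3, C4, C4a, C5, C6, C7, C8, C8a)
1. Last disconnection: the stearate ester at the tertiary C7–O, leading back to carbinol 9.
2. Key disconnection: the carbocycle is opened at C4a=C5 and C6–C7, giving pyranyl 1,2-diketone 6 and the two-carbon unit phosphonoacetaldehyde 7. Forward: a carbene-catalysed cross-acyloin addition (polarity reversal of the aldehyde carbon C6, which attacks the C7 ketone and sets C7), then in the same flask an intramolecular Horner–Wadsworth–Emmons olefination of the ring ketone C4a.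
3. Enabling feature: in 6 the C7 carbonyl is part of a 1,2-dicarbonyl that cannot enolise, because C8a is a fully substituted sp2 carbon of the dihydropyranone ring, and it is the most electrophilic C=O. The ring ketone C4a lies 1,5 to C6, so C5 closes a six-membered ring.
4. Ring order: dihydropyranone ring first (O2–C1 bond by aminomethylenation and cyclisation of a δ-hydroxy-β-diketone; C3 from methyl (R)-3-hydroxybutanoate), carbocycle second. With C1 already on C8a the carbocycle is never pseudo-symmetric, so C7 cannot be scrambled by enolisation.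
5. 6 comes from ketal 5, and 5 from the Claisen product 3 of 3,3-dimethoxybutan-2-one 1 and ester 2.

Key step: step 4

Assumption: diethyl (2-oxoethyl)phosphonate 7 is taken as a commercial reagent (it is otherwise liberated from its commercial diethyl acetal by aqueous acid).

Step 1
Reactants: 1 3,3-dimethoxybutan-2-one; 2 methyl (R)-3-hydroxybutanoate
Product: 3 (7R)-7-hydroxy-2,2-dimethoxyoctane-3,5-dione
Conditions: 1 (3.2 equiv), LDA (3.2 equiv), THF, −78 °C; then 2, −78 to −20 °C; AcOH quench
Reagents that add atoms: none
Why: Crossed Claisen condensation, in which ketone 1 can enolise only at its methyl group (the other α-carbon is the ketal carbon) and the excess enolate absorbs the hydroxyl proton of 2 and the acidic proton of the product β-diketone, as in the usual preparation of δ-hydroxy-β-dicarbonyl compounds from β-hydroxy esters; the carbinol stereocentre of 2 is not touched.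

Step 2
Reactants: 3 (7R)-7-hydroxy-2,2-dimethoxyoctane-3,5-dione
Product: 5 (2R)-5-(2,2-dimethoxypropanoyl)-2-methyl-2,3-dihydro-4H-pyran-4-one, via enaminone 4 (not isolated)
Conditions: Me2NCH(OMe)2 (1.2 equiv), toluene, rt; then PPTS (10 mol%), 60 °C
Reagents that add atoms: N,N-dimethylformamide dimethyl acetal, COC(OC)N(C)C
Why: Aminomethylenation of the β-diketone at its central CH2, then 6-endo-trig addition–elimination of the δ-hydroxyl at the enaminone carbon (a dihydropyranone synthesis of the Maitland–Japp type), should close the pyranone ring with C1 in place; the C3 stereocentre (R, from 2) is not involved and the ketal should survive the anhydrous mild acid.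

Step 3
Reactants: 5 (2R)-5-(2,2-dimethoxypropanoyl)-2-methyl-2,3-dihydro-4H-pyran-4-one
Product: 6 (2R)-2-methyl-5-(2-oxopropanoyl)-2,3-dihydro-4H-pyran-4-one
Conditions: TFA, H2O, CH2Cl2, 0 °C to rt
Reagents that add atoms: water, O
Why: Acid-catalysed hydrolysis of the dimethyl ketal should unveil the 1,2-diketone, the vinylogous-ester ring being of a kind that is itself formed and handled in trifluoroacetic acid.

Step 4
Reactants: 6 (2R)-2-methyl-5-(2-oxopropanoyl)-2,3-dihydro-4H-pyran-4-one; 7 diethyl (2-oxoethyl)phosphonate
Product: 9 (3R,7R)-7-hydroxy-3,7-dimethyl-3,4-dihydro-6H-isochromene-6,8(7H)-dione, via keto phosphonate carbinol 8 (not isolated)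
Conditions: chiral aminoindanol-derived N-C6F5 triazolium BF4 (10 mol%, antipode chosen for Re-face attack at C7), i-Pr2NEt (10 mol%), CH2Cl2, rt; then LiCl, DBU, MeCN, rt to 40 °C (one pot)
Reagents that add atoms: none
Why: Proposed new method: the chiral triazolylidene carbene converts aldehyde 7 into its Breslow intermediate, an acyl-anion equivalent that adds 1,2 to the Re face of the C7 ketone of 6 (the only non-vinylogous, α-dicarbonyl-activated, non-enolisable carbonyl) to give carbinol 8, and LiCl/DBU then generates the phosphonate carbanion at C5, which closes the carbocycle by intramolecular Horner–Wadsworth–Emmons olefination of the ring ketone C4a with loss of diethyl phosphate. The closest known reaction types are the carbene-catalysed enantioselective cross-acyloin (cross-benzoin) addition of aliphatic aldehydes to activated ketones such as α-keto esters, and the intramolecular Horner–Wadsworth–Emmons cyclisation of β-keto phosphonates onto ketones. The six-membered ring C4a–C5–C6–C7–C8–C8a is closed by 6-exo-trig attack of C5 on the C4a carbonyl (oxaphosphetane, then C5=C4a), the C8 carbonyl being out of reach (four-membered ring). The new stereocentre C7 is set under catalyst control when the C6–C7 bond forms, and C3 is untouched. In both stages the step needs 1,2-addition rather than conjugate addition at the alkoxymethylene carbon C1: the α-diketone carbonyl should be far more electrophilic than C1 towards the Breslow intermediate, and the stabilised phosphonate carbanion should add to C1 only reversibly, whereas oxaphosphetane collapse at C4a is irreversible.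

Step 5
Reactants: 9 (3R,7R)-7-hydroxy-3,7-dimethyl-3,4-dihydro-6H-isochromene-6,8(7H)-dione; 10 stearoyl chloride
Product: 11 (3R,7R)-3,7-dimethyl-6,8-dioxo-3,4,7,8-tetrahydro-6H-isochromen-7-yl octadecanoate (target)
Conditions: Et3N, DMAP (cat.), CH2Cl2, 0 °C to rt
Reagents that add atoms: none
Why: DMAP-catalysed acylation (acyl-pyridinium transfer) of the tertiary C7 hydroxyl, the usual way of esterifying the 7-hydroxy group of this 6,8-dione ring system; the C7–O bond is not broken, so both stereocentres are retained.

**Compound list**
1 | 3,3-dimethoxybutan-2-one | CC(=O)C(C)(OC)OC | starting material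
2 | methyl (R)-3-hydroxybutanoate | C[C@@H](O)CC(=O)OC | starting material
3 | (7R)-7-hydroxy-2,2-dimethoxyoctane-3,5-dione | CC(OC)(OC)C(=O)CC(=O)C[C@@H](C)O | intermediate
4 | (7R)-4-[(dimethylamino)methylidene]-7-hydroxy-2,2-dimethoxyoctane-3,5-dione | CC(OC)(OC)C(=O)C(=CN(C)C)C(=O)C[C@@H](C)O | intermediate
5 | (2R)-5-(2,2-dimethoxypropanoyl)-2-methyl-2,3-dihydro-4H-pyran-4-one | CC(OC)(OC)C(=O)C1=CO[C@H](C)CC1=O | intermediate
6 | (2R)-2-methyl-5-(2-oxopropanoyl)-2,3-dihydro-4H-pyran-4-one | CC(=O)C(=O)C1=CO[C@H](C)CC1=O | intermediate
7 | diethyl (2-oxoethyl)phosphonate | CCOP(=O)(CC=O)OCC | starting material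
8 | diethyl [(3S)-3-hydroxy-3-methyl-4-[(2R)-2-methyl-4-oxo-3,4-dihydro-2H-pyran-5-yl]-2,4-dioxobutyl]phosphonate | CCOP(=O)(OCC)CC(=O)[C@@](C)(O)C(=O)C1=CO[C@H](C)CC1=O | intermediate
9 | (3R,7R)-7-hydroxy-3,7-dimethyl-3,4-dihydro-6H-isochromene-6,8(7H)-dione | O[C@]1(C)C(=O)C=C2C[C@@H](C)OC=C2C1=O | intermediate
10 | stearoyl chloride (octadecanoyl chloride) | CCCCCCCCCCCCCCCCCC(Cl)=O | starting material
11 | (3R,7R)-3,7-dimethyl-6,8-dioxo-3,4,7,8-tetrahydro-6H-isochromen-7-yl octadecanoate | CCCCCCCCCCCCCCCCCC(=O)O[C@]1(C)C(=O)C=C2C[C@@H](C)OC=C2C1=O | target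

Total step count: 5. Longest linear sequence: 5 steps (1/2 → 3 → 5 → 6 → 9 → 11).

**Steps most likely to fail**

Step 4 (Proposed new method). What may go wrong:
- conjugate (Stetter-type) addition of the acyl-anion equivalent, or irreversible addition–elimination of the phosphonate carbanion, at the alkoxymethylene carbon C1 instead of 1,2-addition at C7 and olefination at C4a;
- insufficient facial selectivity at C7;
- sluggish olefination of the deactivated ring carbonyl.

The fallback uses known reaction types in isolated stages, sets out from 6 and comes back at 9. 6 is treated with sodium pyruvate and a thiamine-diphosphate-dependent carboligase of the acetohydroxy-acid-synthase type (ThDP, MgSO4, phosphate buffer pH 7, DMSO co-solvent; enzyme or its enantiocomplementary variant selected for the 2R carbinol). This enzyme class transfers the decarboxylated acetyl unit strictly 1,2 to activated ketones and should give (2R)-2-hydroxy-2-methyl-1-[(2R)-2-methyl-4-oxo-3,4-dihydro-2H-pyran-5-yl]butane-1,3-dione F1. The methyl ketone of F1 is then closed onto the ring carbonyl through its titanium enolate (TiCl4, Bu3N, CH2Cl2, −78 °C; kinetically controlled, 1,2-selective aldol addition) to the β-hydroxy ketone (3R,7R)-4a,7-dihydroxy-3,7-dimethyl-3,4,4a,5-tetrahydro-6H-isochromene-6,8(7H)-dione F2 (either configuration at C4a). Acid (TsOH, CH2Cl2) should dehydrate F2 to 9.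

Step 3. What may go wrong: hydrolytic opening or deformylation of the alkoxymethylene vinylogous ester may outrun hydrolysis of the deactivated α-keto ketal. The fallback avoids the ketal and carries the future C7 carbonyl one oxidation level lower; it sets out from 2 and comes back at 6. The lithium enolate of racemic 3-(tert-butyldimethylsilyloxy)butan-2-one F3 (from acetoin and TBSCl) is acylated with 2 as in step 1 to (7R)-2-(tert-butyldimethylsilyloxy)-7-hydroxyoctane-3,5-dione F4. DMF dimethyl acetal, then PPTS, should give, through (7R)-2-(tert-butyldimethylsilyloxy)-4-[(dimethylamino)methylidene]-7-hydroxyoctane-3,5-dione F5, the pyranone (2R)-5-[2-(tert-butyldimethylsilyloxy)propanoyl]-2-methyl-2,3-dihydro-4H-pyran-4-one F6. HF·pyridine frees (2R)-5-(2-hydroxypropanoyl)-2-methyl-2,3-dihydro-4H-pyran-4-one F7, and Dess–Martin oxidation of the secondary carbinol (both epimers converge) should give 6 without aqueous acid.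

Step 1. What may go wrong: incomplete C-acylation by the alkoxide-bearing ester, retro-aldol erosion of the carbinol centre, self-condensation of the enolate, or acid-induced cyclodehydration of the δ-hydroxy-β-diketone on work-up. The fallback switches to a protected-ester Claisen; it sets out from 2 and comes back at 3. Silylation (TBSCl, imidazole, DMF) gives methyl (R)-3-(tert-butyldimethylsilyloxy)butanoate F8. Crossed Claisen condensation with the lithium enolate of 1 (two equivalents now suffice) gives (7R)-7-(tert-butyldimethylsilyloxy)-2,2-dimethoxyoctane-3,5-dione F9, and HF·pyridine returns 3.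

**Further compounds**
F1 | step 4 | (2R)-2-hydroxy-2-methyl-1-[(2R)-2-methyl-4-oxo-3,4-dihydro-2H-pyran-5-yl]butane-1,3-dione | CC(=O)[C@@](C)(O)C(=O)C1=CO[C@H](C)CC1=O
F2 | step 4 | (3R,7R)-4a,7-dihydroxy-3,7-dimethyl-3,4,4a,5-tetrahydro-6H-isochromene-6,8(7H)-dione | O[C@]1(C)C(=O)CC2(O)C[C@@H](C)OC=C2C1=O
F3 | step 3 | 3-(tert-butyldimethylsilyloxy)butan-2-one | CC(=O)C(C)O[Si](C)(C)C(C)(C)C
F4 | step 3 | (7R)-2-(tert-butyldimethylsilyloxy)-7-hydroxyoctane-3,5-dione | CC(O[Si](C)(C)C(C)(C)C)C(=O)CC(=O)C[C@@H](C)O
F5 | step 3 | (7R)-2-(tert-butyldimethylsilyloxy)-4-[(dimethylamino)methylidene]-7-hydroxyoctane-3,5-dione | CC(O[Si](C)(C)C(C)(C)C)C(=O)C(=CN(C)C)C(=O)C[C@@H](C)O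
F6 | step 3 | (2R)-5-[2-(tert-butyldimethylsilyloxy)propanoyl]-2-methyl-2,3-dihydro-4H-pyran-4-one | CC(O[Si](C)(C)C(C)(C)C)C(=O)C1=CO[C@H](C)CC1=O
F7 | step 3 | (2R)-5-(2-hydroxypropanoyl)-2-methyl-2,3-dihydro-4H-pyran-4-one | CC(O)C(=O)C1=CO[C@H](C)CC1=O
F8 | step 1 | methyl (R)-3-(tert-butyldimethylsilyloxy)butanoate | C[C@@H](O[Si](C)(C)C(C)(C)C)CC(=O)OC
F9 | step 1 | (7R)-7-(tert-butyldimethylsilyloxy)-2,2-dimethoxyoctane-3,5-dione | CC(OC)(OC)C(=O)CC(=O)C[C@@H](C)O[Si](C)(C)C(C)(C)C
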